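Less Z is needed for X than is charged to the flask: each turn of the cycle uses one Z, so at 50% conversion X has taken 0.0500 M of the 0.180 M charged. I called the charge less that amount, before any loss to D, the Z margin, 0.130 M, which is the stoichiometric excess of Z at that conversion.

- eta: G 0.10 M; Z 0.36 M; E 2 mM; run made earlier
- flask: G 0.10 M; Z 0.180 M; E 2.0 mM

- eta (time / h: X / %): 0.667: 8.5; 1.33: 10.2; 2.00: 18.9; 2.50: 21.6; 3.00: 23.6; 4.00: 29.6; 5.00: 35.3

(standard deviation of a reading: 1 percentage point)

* factor on the rate of making X when 50% of the G are converted if Z is charged twice over
* factor on the rate when 50% of the G are converted if E is charged at 20 mM instead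

- steps under discussion: Z + E <-> Q; Q -> J; G + J -> L; L -> E + X; 2 Z -> D
- no earlier run changes the charge of E; that part of a forecast is a guess
- no earlier run changes the charge of Z; that part of a forecast is a guess

I built the flask up one process at a time. With the catalytic cycle alone, I took the rate as linear in the charge of E, so 20 mM against 2.0 mM gave a factor 10.0. Next I let the rate follow [Z]. The eta run has the G and E of the flask and twice its Z, so it is the doubled case. Its margin is 0.310 M, which gave a factor 2.38 over the flask.

Last came the correction, the step from two Z to D, which takes two Z per D out of the margin, so that [Z] at 50% conversion is the margin less twice [D], apart from the Z held in the catalyst forms. With a scatter of 1 percentage point, I could not separate that loss from the fall of [G] in the eta readings, so I had no value for [D]. That step contains no E, however, so for a flask with 20 mM of E I took the cycle to gain the factor 10.0 on it. I therefore committed to about 2.38 for doubling Z, with no correction for D, and for E to 10.0 multiplied by the ratio of the two values of [Z] left at 50% conversion, which I expected to be more than 10.0.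

The forecast gave 1.6 for doubling Z and 10.5 for E, on the ground “All catalyst steps are linear in total E”.

The simulation gives 2.27 for doubling Z and 55.3 for E, which is 5.53 times the linear factor.

    Z + E ⇌ Q (K = 2.80 M⁻¹, k = 150 M⁻¹ h⁻¹)
    Q → J (k = 27.0 h⁻¹)
    G + J → L (k = 380 M⁻¹ h⁻¹)
    L → E + X (k = 21.0 h⁻¹)
    2 Z → D (k = 1.10 M⁻¹ h⁻¹)

At 15.0 h the flask stood at 49.7% X and held 0.0592 M D. Two Z per D makes 0.118 M of Z, which is 90.8% of the Z margin, and the Z left in the flask at that time was 6.51% of its charge.

All runs come from a simulation on assumed constants, and the scatter is random.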